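## Retrosynthetic overview

1. The target is reached by a last face-selective epoxidation of the strained C4=C5 (E) alkene. The peroxy-hemiketal ring comes from a (Z)-γ-hydroperoxy enone, made by E→Z photoisomerisation after SN2-type perhydrolysis of a vinyl epoxide and aldol condensation of a C12 methyl ketone with (R)-2-methylglycidal.
2. Key step: the nine-membered ring is closed at C5–C6 by an intramolecular Pd-catalysed coupling of a cyclopropanol-derived ketone homoenolate (C6, β to the C8 carbonyl) with the (E)-alkenyl iodide (C5).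
3. The cyclopropanol comes from a cyclobutane ester (Kulinkovich) and the alkenyl iodide from a terminal alkyne (carboalumination).
4. The cyclobutane comes from Wolff ring contraction of an α-diazocyclopentanone. C1 is set by an anti-selective cuprate addition, and the C11 quaternary centre by a Cu-catalysed enantioselective conjugate addition of a 1-silylvinyl group (masked acetyl) to 3-methylcyclopentenone.
5. Ring order: cyclopentanone (purchased ring) → cyclobutane → nine-membered carbocycle → 1,2-dioxene → oxirane.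

Assumption 1: locants C1–C16 in the explanations are those of the target skeleton (nine-membered ring C1–C9, cyclobutane C1/C9/C10/C11, side chain C12–C16).
Assumption 2: the peroxy-hemiketal carbon C12 is configurationally labile (ring–chain tautomerism), so its configuration is set by equilibration; the anomer drawn in the target is taken to be the one the natural product adopts and is separated from any minor anomer.
Assumption 3: the sense of induction in step 2 is confirmed on the first run; the ligand enantiomer that gives (R)-6 is used.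

## Route

Step 1
Reactants: 1 benzyl(chloro)dimethylsilane; 2 ethynylmagnesium bromide
Product: 3 benzyl(ethynyl)dimethylsilane
Conditions: THF, 0 °C to rt
Reagents that add atoms: none
Why: Grignard silylation (substitution at silicon by the acetylide) gives an alkyne whose benzyldimethylsilyl group can later be oxidised off under basic peroxide conditions; no stereocentre is formed.

Step 2
Reactants: 3 benzyl(ethynyl)dimethylsilane; 4 3-methylcyclopent-2-en-1-one
Product: 6 (R)-3-[1-(benzyldimethylsilyl)ethenyl]-3-methylcyclopentan-1-one, via alkenylalane 5 (not isolated)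
Conditions: 3, iBu2AlH, hexane/THF, 55 °C; then 4, Cu(OTf)2 (5 mol %), chiral sulfonate-bearing imidazolinium salt as NHC precursor (5.5 mol %), THF, −78 to −15 °C; aq. Rochelle salt
Reagents that add atoms: none
Why: Hydroalumination places aluminium geminal to silicon, and the copper–NHC-catalysed enantioselective conjugate addition transfers the 1-silylvinyl group (a masked acetyl, C12/C13) to the β-carbon, creating the quaternary stereocentre (future C11) under catalyst control.

Step 3
Reactants: 6 (R)-3-[1-(benzyldimethylsilyl)ethenyl]-3-methylcyclopentan-1-one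
Product: 8 (S)-4-[1-(benzyldimethylsilyl)ethenyl]-4-methylcyclopent-2-en-1-one, via silyl enol ether 7 (not isolated)
Conditions: LiN(iPr)2, TMSCl, THF, −78 °C; then Pd(OAc)2 (10 mol %), O2 (1 atm), DMSO, 40 °C
Reagents that add atoms: none
Why: Saegusa–Ito dehydrogenation; only the α-position remote from the quaternary carbon has a β-hydrogen, so a single enone forms and the stereocentre is untouched.

Step 4
Reactants: 8 (S)-4-[1-(benzyldimethylsilyl)ethenyl]-4-methylcyclopent-2-en-1-one; 9 (4-bromobut-1-yn-1-yl)trimethylsilane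
Product: 11 {[(3S,4S)-4-[1-(benzyldimethylsilyl)ethenyl]-4-methyl-3-[4-(trimethylsilyl)but-3-yn-1-yl]cyclopent-1-en-1-yl]oxy}trimethylsilane, via Grignard reagent 10 (not isolated)
Conditions: 9, Mg, THF; then CuBr·SMe2 (10 mol %), TMSCl, 8, THF, −78 °C
Reagents that add atoms: chlorotrimethylsilane C[Si](C)(C)Cl
Why: Copper-catalysed conjugate addition with silyl trapping occurs anti to the bulky 1-silylvinyl group, so the C2–C5 chain ends up cis to methyl and trans to the future C12 (sets C1), and the enol ether fixes the enolate towards the future C9.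

Step 5
Reactants: 11 {[(3S,4S)-4-[1-(benzyldimethylsilyl)ethenyl]-4-methyl-3-[4-(trimethylsilyl)but-3-yn-1-yl]cyclopent-1-en-1-yl]oxy}trimethylsilane
Product: 13 (3R,4S)-4-[1-(benzyldimethylsilyl)ethenyl]-2-diazo-4-methyl-3-[4-(trimethylsilyl)but-3-yn-1-yl]cyclopentan-1-one, via trifluoroacetyl ketone 12 (not isolated)
Conditions: MeLi, THF, 0 °C; CF3CO2CH2CF3, −78 °C; then MsN3, Et3N, H2O, MeCN, rt
Reagents that add atoms: methanesulfonyl azide CS(=O)(=O)N=[N+]=[N-]
Why: MeLi regenerates the regiodefined lithium enolate, trifluoroacetylation activates C9, and detrifluoroacetylative diazo transfer (Regitz-type) installs the diazo group without touching a stereocentre.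

Step 6
Reactants: 13 (3R,4S)-4-[1-(benzyldimethylsilyl)ethenyl]-2-diazo-4-methyl-3-[4-(trimethylsilyl)but-3-yn-1-yl]cyclopentan-1-one
Product: 16 methyl (1R,2S,3S)-3-[1-(benzyldimethylsilyl)ethenyl]-2-(but-3-yn-1-yl)-3-methylcyclobutane-1-carboxylate, via ketene 14 (not isolated), via silylalkyne ester 15 (not isolated)
Conditions: hν (365 nm), MeOH, rt; then NaOMe, MeOH, 45 °C
Reagents that add atoms: methanol CO
Why: Photochemical Wolff rearrangement contracts the ring (C10 migrates, C1 and C11 untouched), methanol traps the ketene, and methoxide equilibrates C9 to the all-pseudo-equatorial trans ester (sets C9) while removing the alkynyl silyl group.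

Step 7
Reactants: 16 methyl (1R,2S,3S)-3-[1-(benzyldimethylsilyl)ethenyl]-2-(but-3-yn-1-yl)-3-methylcyclobutane-1-carboxylate
Product: 18 methyl (1R,2S,3S)-3-[1-(benzyldimethylsilyl)ethenyl]-2-[(3E)-4-iodo-3-methylbut-3-en-1-yl]-3-methylcyclobutane-1-carboxylate, via alkenylalane 17 (not isolated)
Conditions: AlMe3 (3 equiv), Cp2ZrCl2 (0.3 equiv), H2O (1 equiv), CH2Cl2, −23 °C; then I2, THF, −23 to 0 °C
Reagents that add atoms: trimethylaluminium C[Al](C)C; iodine II
Why: Negishi zirconium-catalysed syn-carboalumination of the terminal alkyne and iodinolysis with retention give the (E)-trisubstituted alkenyl iodide, fixing the C4=C5 geometry; the ester survives at low temperature.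

Step 8
Reactants: 18 methyl (1R,2S,3S)-3-[1-(benzyldimethylsilyl)ethenyl]-2-[(3E)-4-iodo-3-methylbut-3-en-1-yl]-3-methylcyclobutane-1-carboxylate
Product: 19 1-{(1R,2S,3S)-3-[1-(benzyldimethylsilyl)ethenyl]-2-[(3E)-4-iodo-3-methylbut-3-en-1-yl]-3-methylcyclobutyl}cyclopropan-1-ol
Conditions: EtMgBr (3 equiv), Ti(OiPr)4 (0.5 equiv), THF, 0 °C to rt
Reagents that add atoms: ethylmagnesium bromide CC[Mg]Br
Why: Kulinkovich cyclopropanation of the ester gives the 1-substituted cyclopropanol, a latent homoenolate of the C8 ketone that carries C6 and C7.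

Step 9
Reactants: 19 1-{(1R,2S,3S)-3-[1-(benzyldimethylsilyl)ethenyl]-2-[(3E)-4-iodo-3-methylbut-3-en-1-yl]-3-methylcyclobutyl}cyclopropan-1-ol
Product: 20 (1S,4E,9R,11S)-11-[1-(benzyldimethylsilyl)ethenyl]-4,11-dimethylbicyclo[7.2.0]undec-4-en-8-one
Conditions: Pd(OAc)2 (10 mol %), XPhos (20 mol %), Cs2CO3 (2 equiv), toluene, 80 °C, syringe-pump addition to 2 mM
Reagents that add atoms: none
Why: Proposed new method: the alkenyl iodide adds oxidatively to zerovalent palladium, the cyclopropanol exchanges onto divalent palladium as its alkoxide, strain-driven β-carbon elimination gives the palladium homoenolate (C6, normally the electrophilic β-carbon of the C8 ketone) as a ten-membered palladacycle, and C(sp3)–C(sp2) reductive elimination closes the nine-membered ring with retention of the E geometry; the closest known reactions are the intermolecular Pd-catalysed ring-opening cross-coupling of cyclopropanols with aryl and alkenyl halides and B-alkyl Suzuki macrocyclisations that close (E)-cyclononenes, and base equilibration at C9 keeps the more stable trans ring fusion.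

Step 10
Reactants: 20 (1S,4E,9R,11S)-11-[1-(benzyldimethylsilyl)ethenyl]-4,11-dimethylbicyclo[7.2.0]undec-4-en-8-one
Product: 21 (1S,4E,9R,11S)-11-[1-(benzyldimethylsilyl)ethenyl]-4,11-dimethyl-8-methylidenebicyclo[7.2.0]undec-4-ene
Conditions: Ph3PCH3Br, KOtBu, toluene, 0 to 50 °C
Reagents that add atoms: methyltriphenylphosphonium bromide C[P+](c1ccccc1)(c1ccccc1)c1ccccc1.[Br-]
Why: Wittig methylenation of the C8 ketone installs the exocyclic alkene; any C9 epimerisation under the basic conditions funnels to the trans-fused isomer.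

Step 11
Reactants: 21 (1S,4E,9R,11S)-11-[1-(benzyldimethylsilyl)ethenyl]-4,11-dimethyl-8-methylidenebicyclo[7.2.0]undec-4-ene
Product: 23 1-[(1S,4E,9R,11S)-4,11-dimethyl-8-methylidenebicyclo[7.2.0]undec-4-en-11-yl]ethan-1-one, via fluorosilane 22 (not isolated)
Conditions: Bu4NF, THF, 0 °C; then H2O2 (30 %), KHCO3, MeOH, rt
Reagents that add atoms: hydrogen peroxide OO
Why: Tamao–Fleming-type oxidation: fluoride removes the benzyl group from silicon and alkaline peroxide oxidises the C–Si bond to an enol that tautomerises to the C12 methyl ketone, under conditions that do not attack unactivated alkenes.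

Step 12
Reactants: 24 2-methylprop-2-en-1-ol
Product: 25 (S)-(2-methyloxiran-2-yl)methanol
Conditions: tBuOOH, Ti(OiPr)4 (5 mol %), L-(+)-diethyl tartrate (6 mol %), 4 Å sieves, CH2Cl2, −20 °C
Reagents that add atoms: tert-butyl hydroperoxide CC(C)(C)OO
Why: Sharpless asymmetric epoxidation with the L-(+)-tartrate ligand gives the (S)-epoxy alcohol, setting the future C15 centre by reagent control.

Step 13
Reactants: 25 (S)-(2-methyloxiran-2-yl)methanol
Product: 26 (R)-2-methyloxirane-2-carbaldehyde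
Conditions: TEMPO (10 mol %), PhI(OAc)2, CH2Cl2, 0 °C; used as a dried solution
Reagents that add atoms: none
Why: Oxoammonium (TEMPO) oxidation of the primary alcohol gives the non-enolisable epoxy aldehyde without touching the quaternary stereocentre (the descriptor changes only through CIP priorities).

Step 14
Reactants: 23 1-[(1S,4E,9R,11S)-4,11-dimethyl-8-methylidenebicyclo[7.2.0]undec-4-en-11-yl]ethan-1-one; 26 (R)-2-methyloxirane-2-carbaldehyde
Product: 29 (2E)-1-[(1S,4E,9R,11S)-4,11-dimethyl-8-methylidenebicyclo[7.2.0]undec-4-en-11-yl]-3-[(2S)-2-methyloxiran-2-yl]prop-2-en-1-one, via aldol adduct 27 (not isolated), via mesylate 28 (not isolated)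
Conditions: LiN(iPr)2, THF, −78 °C; 26; then MsCl, −78 to 0 °C; DBU, rt
Reagents that add atoms: none
Why: Aldol addition of the kinetic methyl-ketone enolate to the epoxy aldehyde followed by mesylation and E1cB elimination (aldol condensation) forms the C13=C14 bond as the E-enone and leaves the epoxide stereocentre intact.

Step 15
Reactants: 29 (2E)-1-[(1S,4E,9R,11S)-4,11-dimethyl-8-methylidenebicyclo[7.2.0]undec-4-en-11-yl]-3-[(2S)-2-methyloxiran-2-yl]prop-2-en-1-one
Product: 30 (2E,4R)-1-[(1S,4E,9R,11S)-4,11-dimethyl-8-methylidenebicyclo[7.2.0]undec-4-en-11-yl]-4-hydroperoxy-5-hydroxy-4-methylpent-2-en-1-one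
Conditions: anhydrous H2O2 in Et2O (10 equiv), H3PMo12O40 (2 mol %), 0 °C to rt
Reagents that add atoms: hydrogen peroxide OO
Why: Acid-catalysed perhydrolysis of the 2,2-disubstituted epoxide at its tertiary carbon with inversion (the electron-poor enone disfavours an allyl cation, keeping the opening SN2-like) sets C15 as R, and the E geometry keeps the carbonyl oxygen from competing as an internal nucleophile.

Step 16
Reactants: 30 (2E,4R)-1-[(1S,4E,9R,11S)-4,11-dimethyl-8-methylidenebicyclo[7.2.0]undec-4-en-11-yl]-4-hydroperoxy-5-hydroxy-4-methylpent-2-en-1-one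
Product: 31 (2R,3E)-5-[(1S,4E,9R,11S)-4,11-dimethyl-8-methylidenebicyclo[7.2.0]undec-4-en-11-yl]-2-hydroperoxy-2-methyl-5-oxopent-3-en-1-yl acetate
Conditions: vinyl acetate, Novozym 435 (immobilised Candida antarctica lipase B), tBuOMe, 25 °C
Reagents that add atoms: vinyl acetate C=COC(C)=O
Why: Lipase-catalysed transesterification acetylates the primary alcohol under neutral conditions and leaves the hindered tertiary hydroperoxide free, which avoids perester formation.

Step 17
Reactants: 31 (2R,3E)-5-[(1S,4E,9R,11S)-4,11-dimethyl-8-methylidenebicyclo[7.2.0]undec-4-en-11-yl]-2-hydroperoxy-2-methyl-5-oxopent-3-en-1-yl acetate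
Product: 33 {(3R,6S)-6-[(1S,4E,9R,11S)-4,11-dimethyl-8-methylidenebicyclo[7.2.0]undec-4-en-11-yl]-6-hydroxy-3-methyl-3,6-dihydro-1,2-dioxin-3-yl}methyl acetate, via Z-hydroperoxy enone 32 (not isolated)
Conditions: hν (350 nm), MeCN, 0 °C, dilute
Reagents that add atoms: none
Why: Enone E→Z photoisomerisation, with the Z isomer drained from the photostationary mixture by intramolecular addition of the hydroperoxide to the ketone (ring–chain tautomerism to the 1,2-dioxin-3-ol); C15 is untouched and C12 is set by equilibration.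

Step 18
Reactants: 33 {(3R,6S)-6-[(1S,4E,9R,11S)-4,11-dimethyl-8-methylidenebicyclo[7.2.0]undec-4-en-11-yl]-6-hydroxy-3-methyl-3,6-dihydro-1,2-dioxin-3-yl}methyl acetate
Product: 34 {(3R,6S)-6-[(1S,4S,5S,9R,11S)-4,5-epoxy-4,11-dimethyl-8-methylidenebicyclo[7.2.0]undecan-11-yl]-6-hydroxy-3-methyl-3,6-dihydro-1,2-dioxin-3-yl}methyl acetate (target)
Conditions: mCPBA (1.05 equiv), NaHCO3, CH2Cl2, −20 °C
Reagents that add atoms: 3-chloroperoxybenzoic acid OOC(=O)c1cccc(Cl)c1
Why: Prilezhaev epoxidation picks the strained trisubstituted E-cycloalkene over the exocyclic and dioxene alkenes and attacks its exposed outer face, as in the caryophyllene series, giving mainly the (4S,5S)-oxide (minor epimer removed by chromatography).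

## Compound list

1 | benzyl(chloro)dimethylsilane | C[Si](C)(Cl)Cc1ccccc1 | starting material
2 | ethynylmagnesium bromide | C#C[Mg]Br | starting material
3 | benzyl(ethynyl)dimethylsilane | C#C[Si](C)(C)Cc1ccccc1 | intermediate
4 | 3-methylcyclopent-2-en-1-one | CC1=CC(=O)CC1 | starting material
5 | [1-(benzyldimethylsilyl)ethenyl]bis(2-methylpropyl)alane (not isolated) | C=C([Si](C)(C)Cc1ccccc1)[Al](CC(C)C)CC(C)C | intermediate
6 | (R)-3-[1-(benzyldimethylsilyl)ethenyl]-3-methylcyclopentan-1-one | O=C1C[C@](C)(C(=C)[Si](C)(C)Cc2ccccc2)CC1 | intermediate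
7 | {[(4R)-4-[1-(benzyldimethylsilyl)ethenyl]-4-methylcyclopent-1-en-1-yl]oxy}trimethylsilane (not isolated) | C[Si](C)(C)OC1=CC[C@@](C)(C(=C)[Si](C)(C)Cc2ccccc2)C1 | intermediate
8 | (S)-4-[1-(benzyldimethylsilyl)ethenyl]-4-methylcyclopent-2-en-1-one | O=C1C[C@](C)(C(=C)[Si](C)(C)Cc2ccccc2)C=C1 | intermediate
9 | (4-bromobut-1-yn-1-yl)trimethylsilane | C[Si](C)(C)C#CCCBr | starting material
10 | [4-(trimethylsilyl)but-3-yn-1-yl]magnesium bromide (not isolated) | C[Si](C)(C)C#CCC[Mg]Br | intermediate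
11 | {[(3S,4S)-4-[1-(benzyldimethylsilyl)ethenyl]-4-methyl-3-[4-(trimethylsilyl)but-3-yn-1-yl]cyclopent-1-en-1-yl]oxy}trimethylsilane (chain cis to methyl) | C[Si](C)(C)OC1=C[C@H](CCC#C[Si](C)(C)C)[C@@](C)(C(=C)[Si](C)(C)Cc2ccccc2)C1 | intermediate
12 | 2-(trifluoroacetyl) ketone from 11, ring stereocentres as in 11, C2 unassigned (not isolated) | O=C1C[C@](C)(C(=C)[Si](C)(C)Cc2ccccc2)[C@@H](CCC#C[Si](C)(C)C)C1C(=O)C(F)(F)F | intermediate
13 | (3R,4S)-4-[1-(benzyldimethylsilyl)ethenyl]-2-diazo-4-methyl-3-[4-(trimethylsilyl)but-3-yn-1-yl]cyclopentan-1-one | O=C1C[C@](C)(C(=C)[Si](C)(C)Cc2ccccc2)[C@@H](CCC#C[Si](C)(C)C)C1=[N+]=[N-] | intermediate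
14 | cyclobutylidene ketene from 13, chain cis to methyl (not isolated) | O=C=C1C[C@](C)(C(=C)[Si](C)(C)Cc2ccccc2)[C@H]1CCC#C[Si](C)(C)C | intermediate
15 | methyl 3-[1-(benzyldimethylsilyl)ethenyl]-3-methyl-2-[4-(trimethylsilyl)but-3-yn-1-yl]cyclobutane-1-carboxylate, C1 epimer mixture (not isolated) | COC(=O)C1C[C@](C)(C(=C)[Si](C)(C)Cc2ccccc2)[C@H]1CCC#C[Si](C)(C)C | intermediate
16 | methyl (1R,2S,3S)-3-[1-(benzyldimethylsilyl)ethenyl]-2-(but-3-yn-1-yl)-3-methylcyclobutane-1-carboxylate | C#CCC[C@H]1[C@H](C(=O)OC)C[C@]1(C)C(=C)[Si](C)(C)Cc1ccccc1 | intermediate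
17 | (E)-alkenyl(dimethyl)alane from 16 (not isolated) | C[Al](C)/C=C(\C)CC[C@H]1[C@H](C(=O)OC)C[C@]1(C)C(=C)[Si](C)(C)Cc1ccccc1 | intermediate
18 | methyl (1R,2S,3S)-3-[1-(benzyldimethylsilyl)ethenyl]-2-[(3E)-4-iodo-3-methylbut-3-en-1-yl]-3-methylcyclobutane-1-carboxylate | I/C=C(\C)CC[C@H]1[C@H](C(=O)OC)C[C@]1(C)C(=C)[Si](C)(C)Cc1ccccc1 | intermediate
19 | 1-{(1R,2S,3S)-3-[1-(benzyldimethylsilyl)ethenyl]-2-[(3E)-4-iodo-3-methylbut-3-en-1-yl]-3-methylcyclobutyl}cyclopropan-1-ol | I/C=C(\C)CC[C@H]1[C@H](C2(O)CC2)C[C@]1(C)C(=C)[Si](C)(C)Cc1ccccc1 | intermediate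
20 | (1S,4E,9R,11S)-11-[1-(benzyldimethylsilyl)ethenyl]-4,11-dimethylbicyclo[7.2.0]undec-4-en-8-one | O=C1CC/C=C(\C)CC[C@H]2[C@H]1C[C@]2(C)C(=C)[Si](C)(C)Cc1ccccc1 | intermediate
21 | (1S,4E,9R,11S)-11-[1-(benzyldimethylsilyl)ethenyl]-4,11-dimethyl-8-methylidenebicyclo[7.2.0]undec-4-ene | C=C1CC/C=C(\C)CC[C@H]2[C@H]1C[C@]2(C)C(=C)[Si](C)(C)Cc1ccccc1 | intermediate
22 | (1S,4E,9R,11S)-11-[1-(fluorodimethylsilyl)ethenyl]-4,11-dimethyl-8-methylidenebicyclo[7.2.0]undec-4-ene (not isolated) | C=C1CC/C=C(\C)CC[C@H]2[C@H]1C[C@]2(C)C(=C)[Si](C)(C)F | intermediate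
23 | 1-[(1S,4E,9R,11S)-4,11-dimethyl-8-methylidenebicyclo[7.2.0]undec-4-en-11-yl]ethan-1-one | C=C1CC/C=C(\C)CC[C@H]2[C@H]1C[C@]2(C)C(C)=O | intermediate
24 | 2-methylprop-2-en-1-ol | C=C(C)CO | starting material
25 | (S)-(2-methyloxiran-2-yl)methanol | OC[C@@]1(C)CO1 | intermediate
26 | (R)-2-methyloxirane-2-carbaldehyde | O=C[C@@]1(C)CO1 | intermediate
27 | aldol adduct of 23 and 26, C14 epimers, epoxide carbon as in 26 (not isolated) | C=C1CC/C=C(\C)CC[C@H]2[C@H]1C[C@]2(C)C(=O)CC(O)[C@@]3(C)CO3 | intermediate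
28 | methanesulfonate of 27 (not isolated) | C=C1CC/C=C(\C)CC[C@H]2[C@H]1C[C@]2(C)C(=O)CC(OS(C)(=O)=O)[C@@]3(C)CO3 | intermediate
29 | (2E)-1-[(1S,4E,9R,11S)-4,11-dimethyl-8-methylidenebicyclo[7.2.0]undec-4-en-11-yl]-3-[(2S)-2-methyloxiran-2-yl]prop-2-en-1-one | C=C1CC/C=C(\C)CC[C@H]2[C@H]1C[C@]2(C)C(=O)/C=C/[C@@]3(C)CO3 | intermediate
30 | (2E,4R)-1-[(1S,4E,9R,11S)-4,11-dimethyl-8-methylidenebicyclo[7.2.0]undec-4-en-11-yl]-4-hydroperoxy-5-hydroxy-4-methylpent-2-en-1-one | C=C1CC/C=C(\C)CC[C@H]2[C@H]1C[C@]2(C)C(=O)/C=C/[C@](C)(CO)OO | intermediate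
31 | (2R,3E)-5-[(1S,4E,9R,11S)-4,11-dimethyl-8-methylidenebicyclo[7.2.0]undec-4-en-11-yl]-2-hydroperoxy-2-methyl-5-oxopent-3-en-1-yl acetate | C=C1CC/C=C(\C)CC[C@H]2[C@H]1C[C@]2(C)C(=O)/C=C/[C@](C)(COC(C)=O)OO | intermediate
32 | (3Z) isomer of 31 (not isolated) | C=C1CC/C=C(\C)CC[C@H]2[C@H]1C[C@]2(C)C(=O)/C=C\[C@](C)(COC(C)=O)OO | intermediate
33 | {(3R,6S)-6-[(1S,4E,9R,11S)-4,11-dimethyl-8-methylidenebicyclo[7.2.0]undec-4-en-11-yl]-6-hydroxy-3-methyl-3,6-dihydro-1,2-dioxin-3-yl}methyl acetate | C=C1CC/C=C(\C)CC[C@H]2[C@H]1C[C@]2(C)[C@]3(O)C=C[C@](C)(COC(C)=O)OO3 | intermediate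
34 | {(3R,6S)-6-[(1S,4S,5S,9R,11S)-4,5-epoxy-4,11-dimethyl-8-methylidenebicyclo[7.2.0]undecan-11-yl]-6-hydroxy-3-methyl-3,6-dihydro-1,2-dioxin-3-yl}methyl acetate (CNP0169860.2) | C=C1CC[C@@H]2O[C@@]2(C)CC[C@H]2[C@H]1C[C@]2(C)[C@]1(O)C=C[C@](C)(COC(C)=O)OO1 | target

## Step count and risks

Total step count: 18. Longest linear sequence: 16 steps (steps 1–11 and 14–18, from 1 to 34); steps 12–13 form the side branch to aldehyde 26.

Most likely to fail, in order: step 9, step 15, step 17.

Step 9 (Pd homoenolate macrocyclisation). The risks are β-hydride elimination of the palladium homoenolate to the enone and oligomerisation instead of closure of the strained nine-membered ring. The fallback sets out from ester 18 and comes back at ketone 20. Ester 18 is converted with MeNH(OMe)·HCl and iPrMgCl into Weinreb amide F1, and vinylmagnesium bromide then gives vinyl ketone F2. The ring is closed by a nickel-catalysed intramolecular reductive conjugate addition of the alkenyl iodide to the enone (NiCl2·glyme, neocuproine, Mn powder, Et3SiCl, DMF, high dilution). This joins the same two carbons, the enone β-carbon C6 and the iodide carbon C5, under reducing conditions and gives triethylsilyl enol ether F3. K2CO3 in MeOH then releases ketone 20.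

Step 15 (perhydrolysis next to the strained ring alkene). The risks are epoxidation or acid-induced transannular reaction of the C4=C5 alkene and attack at C16 instead of C15. The fallback moves the peroxide-forming step to a small fragment; it sets out from aldehyde 26 and comes back at 31.
- Wittig reaction of 26 with Ph3P=CHCO2Et gives epoxy enoate F4, which has the same electronic situation at the epoxide as 29 but no sensitive alkene.
- Perhydrolysis under the step 15 conditions gives hydroperoxy alcohol F5, and lipase acetylation gives acetate F6.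
- 2-Methoxypropene with pyridinium tosylate gives peroxyketal F7, and ozonolysis with Me2S work-up gives peroxy aldehyde F8.
- The lithium enolate of 23 adds to F8 to give aldol adduct F9; mesylation gives mesylate F10 and DBU elimination gives enone peroxyketal F11.
- AcOH/H2O/THF removes the peroxyketal and returns hydroperoxide 31.

Step 17 (photoisomerisation of a hydroperoxide-bearing enone). The risks are sensitised O–O cleavage and an incomplete E→Z drain. The fallback isomerises before the peroxide exists and closes the ring at the other end; it sets out from epoxy enone 29 and comes back at 33. Irradiation of 29 (350 nm) gives Z-epoxy enone F12. Ethereal H2O2 with a trace of pyridinium tosylate forms perhydrate F13 at the ketone. Its hydroperoxy group opens the epoxide at C15 in a 6-exo fashion with inversion to give dioxinol alcohol F14; the known hazard is competing 5-exo attack by the carbonyl oxygen. Ac2O/pyridine at 0 °C then acetylates the primary alcohol to give 33.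

Further compounds
F1 | step 9 | (1R,2S,3S)-3-[1-(benzyldimethylsilyl)ethenyl]-2-[(3E)-4-iodo-3-methylbut-3-en-1-yl]-N-methoxy-N,3-dimethylcyclobutane-1-carboxamide | I/C=C(\C)CC[C@H]1[C@H](C(=O)N(C)OC)C[C@]1(C)C(=C)[Si](C)(C)Cc1ccccc1
F2 | step 9 | 1-{(1R,2S,3S)-3-[1-(benzyldimethylsilyl)ethenyl]-2-[(3E)-4-iodo-3-methylbut-3-en-1-yl]-3-methylcyclobutyl}prop-2-en-1-one | I/C=C(\C)CC[C@H]1[C@H](C(=O)C=C)C[C@]1(C)C(=C)[Si](C)(C)Cc1ccccc1
F3 | step 9 | triethylsilyl enol ether (C7=C8) of ketone 20 | CC[Si](CC)(CC)OC1=CC/C=C(\C)CC[C@H]2[C@H]1C[C@]2(C)C(=C)[Si](C)(C)Cc1ccccc1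
F4 | step 15 | ethyl (2E)-3-[(2S)-2-methyloxiran-2-yl]prop-2-enoate | CCOC(=O)/C=C/[C@@]1(C)CO1
F5 | step 15 | ethyl (2E,4R)-4-hydroperoxy-5-hydroxy-4-methylpent-2-enoate | CCOC(=O)/C=C/[C@](C)(CO)OO
F6 | step 15 | ethyl (2E,4R)-5-acetoxy-4-hydroperoxy-4-methylpent-2-enoate | CCOC(=O)/C=C/[C@](C)(COC(C)=O)OO
F7 | step 15 | ethyl (2E,4R)-5-acetoxy-4-[(2-methoxypropan-2-yl)peroxy]-4-methylpent-2-enoate | CCOC(=O)/C=C/[C@](C)(COC(C)=O)OOC(C)(C)OC
F8 | step 15 | (2S)-2-[(2-methoxypropan-2-yl)peroxy]-2-methyl-3-oxopropyl acetate | O=C[C@](C)(COC(C)=O)OOC(C)(C)OC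
F9 | step 15 | aldol adduct of 23 and F8 (C14 epimers) | C=C1CC/C=C(\C)CC[C@H]2[C@H]1C[C@]2(C)C(=O)CC(O)[C@](C)(COC(C)=O)OOC(C)(C)OC
F10 | step 15 | methanesulfonate of F9 | C=C1CC/C=C(\C)CC[C@H]2[C@H]1C[C@]2(C)C(=O)CC(OS(C)(=O)=O)[C@](C)(COC(C)=O)OOC(C)(C)OC
F11 | step 15 | 2-methoxypropan-2-yl peroxyketal of hydroperoxide 31 | C=C1CC/C=C(\C)CC[C@H]2[C@H]1C[C@]2(C)C(=O)/C=C/[C@](C)(COC(C)=O)OOC(C)(C)OC
F12 | step 17 | (2Z) isomer of epoxy enone 29 | C=C1CC/C=C(\C)CC[C@H]2[C@H]1C[C@]2(C)C(=O)/C=C\[C@@]3(C)CO3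
F13 | step 17 | perhydrate (1-hydroperoxy-1-hydroxy adduct) of F12 | C=C1CC/C=C(\C)CC[C@H]2[C@H]1C[C@]2(C)C(O)(OO)/C=C\[C@@]3(C)CO3
F14 | step 17 | (3R,6S)-6-[(1S,4E,9R,11S)-4,11-dimethyl-8-methylidenebicyclo[7.2.0]undec-4-en-11-yl]-3-(hydroxymethyl)-3-methyl-3,6-dihydro-1,2-dioxin-6-ol | C=C1CC/C=C(\C)CC[C@H]2[C@H]1C[C@]2(C)[C@]3(O)C=C[C@](C)(CO)OO3
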